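Remarks on the chemistry. (a) Locants: C7, C8, C9 and C7', C8', C9' are the two halves of the furofuran; ring C (syringyl) sits on C7 and ring D (syringyl) on C7'; units A, B and E are the three arylglycerol units with guaiacyl rings A, B and E (B on ring C, A on ring B, E on ring D), each with its own C7, C8, C9. (b) Both enantiomers of 4-benzyl-3-(chloroacetyl)-1,3-oxazolidin-2-one (24, 36) are assumed purchasable; otherwise each costs one N-acylation of the oxazolidinone. (c) In long names "furofuran" means the (1R,3aS,4R,6aS)-tetrahydro-1H,3H-furo[3,4-c]furan core, TBS is tert-butyldimethylsilyl and TIPS is tri(propan-2-yl)silyl.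

## Analysis of the target

The target is a lignan pentamer built on a cis-fused 3,7-dioxabicyclo[3.3.0]octane (furofuran) made of C7, C8, C9 and C7', C8', C9'. Each benzylic carbon carries a syringyl ring (ring C on C7, ring D on C7'), and each syringyl O-4 is bound to C8 of a guaiacylglycerol unit. Ring C carries two units in a row (unit B, whose guaiacyl oxygen holds unit A) and ring D carries one (unit E); the phenols of rings A and E are free. There are ten stereocentres. The core is (7R,8S,7'R,8'S) with both aryl groups exo (H7/H8 trans, H8/H8' cis). All three side-chain units are erythro: B and E are (7S,8R), A is the mirror-image (7R,8S). The aryl ether links insulate the units from the core and from each other, so every unit needs its own reagent control, whereas inside the core C7 can direct C8 and C8'. Sensitive points are the benzylic C–O bonds of the core (ionisation and epimerisation in acid), the p-oxygenated benzylic alcohols of the side chains (cations, quinone methides) and the aryloxy group next to a carbonyl in any chain precursor (elimination). The synthesis is hard because the core is C2-symmetric while its substitution is not, so two hindered 2,6-dimethoxyphenol oxygens must be told apart, and because three units of two different absolute configurations must be attached. The strategy rests on the C8–C8' fusion bond: C8 and C8' lie 1,6 to each other in a nine-membered ring made of C9, C8, C7, the ring oxygen, C9', C8', C7' and an O–CH2 ester link, which is the array of a [3,3] shift.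

## Retrosynthetic reasoning

Target 49 to 48. The last step only removes silicon. The two phenols and four alcohols of units A and E are silyl ethers in 48, so one fluoride treatment ends the synthesis and no acid meets the benzylic alcohols or the furofuran.

Unit B: 48 back through 47 and 46 to imide 34 and aldehyde 44. The C7–C8 bond of unit B is cut because C8 then belongs to an aryloxyacetyl imide, whose boron enolate gives absolute control at C8, and because the aldehyde partner can carry unit A complete. Forward, a syn aldol sets C8 and gives C7 as the threo epimer (46), displacement with inversion at C7 makes the unit erythro (47), and reductive removal of the auxiliary gives the C9 alcohol (48).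

Aldehyde 44 back to 35, 36 and 27. The same three operations, run with the mirror-image auxiliary 36 on the small imide 37, give unit A in 41. Silylation (42) and bromine-to-formyl exchange give 44. Building unit A off the core keeps one full aldol cycle away from the precious core; aldehyde 27 comes from vanillin 26.

Unit E and the order of events: 34 back through 33, 32, 31, 30 and 29 to imide 25 and aldehyde 27, then to phenol 23, chloride 24 and core 22. The two core phenols are kept apart as a benzyl ether (ring C) and a silyl ether (ring D). Ring D is freed first, unit E is built and silylated, and only then is the ring C benzyl group removed by hydrogenolysis (32 to 33), when nothing else in the molecule is benzylated or reducible.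

Core 22 back to diol 21, then to lactol 17 and Grignard reagent 20. The C9–O–C7' bond is cut at the benzylic carbon, where a cation forms easily and both C7' epimers converge, and the C7'–aryl bond is cut to a lactol and an aryl nucleophile that brings its own phenol protection. This places the differently protected ring D on a core that already carries ring C.

Lactol 17 back to alcohol 15 and acid 14. C9 needs only reduction and the vinyl group is a masked C7' aldehyde; the extra carbon is lost on cleavage.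

Acid 14 back to lactone 11 (key disconnection). The C8–C8' bond is cut and the carboxyl oxygen is reconnected to the vinyl terminus. This turns a tetrahydrofuran with three contiguous stereocentres into a nine-membered lactone with one, and forward one sigmatropic shift forms the bond, the ring and two stereocentres.

Lactone 11 back to seco acid 9, ester 8, and then hydroxy ester 4 with imidate 7. The ester C–O bond is cut first and then the C7–O ether bond, which leaves a β-hydroxy ester whose single stereocentre comes from catalytic reduction of keto ester 3. Keto ester 3 comes from ketone 2 and acetosyringone 1; imidate 7 comes from diol 5 through acetate 6.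

## Alternatives that were turned down

Alternative 1: two-directional anti aldol on the finished core. The disconnection cuts the C7–C8 bonds of units B and E at once. The enantiopure core bisphenol A2 would be O-alkylated and turned into the bis(Z ketene silyl thioacetal) A3. Sn(OTf)2 with a chiral diamine would then join both termini to O-benzylvanillin A4 and give the bis(erythro 2-aryloxy-3-hydroxy thioester) A1.
- For it: one step makes two C–C bonds and four stereocentres, and it gives the erythro series directly. On this point it is stronger than the chosen route, which needs a syn aldol followed by an inversion for each unit.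
- Against it: it presupposes A2 and so leaves the four core stereocentres unsolved. A1 is C2-symmetric with two identical benzylated guaiacyl termini, while the target needs a third unit on only one of them, so a statistical mono-functionalisation would follow. The reagent-controlled addition has precedent for benzyloxy-substituted ketene silyl thioacetals, not for bulky 2,6-dimethoxyaryloxy ones, and stoichiometric divalent tin triflate would meet the acid-labile furofuran.
- In comparison, the chosen strategy delivers the core stereocentres and two phenols that differ from the start (benzyl on ring C, silyl on ring D), so the chains go on one after the other without statistics.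

Alternative 2: three-component Michael–aldol on a chiral butenolide. The disconnection cuts C7–C8 and C8'–C7'. The lithiated aryl dithiane A7 would add to the β-carbon of 5-(menthyloxy)furan-2(5H)-one A6 anti to the menthyloxy group, and the lactone enolate would capture 4-(allyloxy)-3,5-dimethoxybenzaldehyde A8, giving the trans,trans lactone acetal A5.
- For it: it is more convergent than the chosen route, with both aryl rings and two C–C bonds in one flask; it uses a cheap chiral template, needs no medium ring, and the two phenols are already distinguished (benzyl and allyl). On convergence and on phenol differentiation it is as good or better.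
- Against it: A5 has no stereocentre at C7 (dithiane) and an epimeric mixture at C7', so both benzylic centres would have to be set later in two cation-mediated ring closures, against one in the chosen route. Between A5 and the furofuran lie dithiane removal, ketone reduction, reduction of the lactone and of the acetal carbon, and loss of menthol. Residual sulfur also threatens later hydrogenolysis.
- In comparison, the chosen strategy sets C8 and C8' in a stereospecific pericyclic step under the control of C7, which comes from a catalytic reduction and is never reset.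

Alternative 3: twofold arylzinc addition to a bis-oxocarbenium core. The disconnection cuts both aryl–C7 bonds. Bromotrimethylsilane would ionise the bis(lactol acetate) A10, and two equivalents of the fully elaborated arylzinc bromide A11 would attack from the convex face to give the protected core A9.
- For it: it is the most convergent plan, with the side-chain stereocentres made on small molecules, and convex-face attack on a bicyclic oxocarbenium ion is a more reliable way to exo aryl groups than the cation closure used here. On C7/C7' control it is stronger.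
- Against it: the addition is symmetric, so A9 again has two identical termini and the third unit would have to be placed on one of two equal phenols. The enantiopure source of the two fusion centres of A10 is not addressed. A11 carries a benzylic acetal oxygen on an electron-rich ring that the Lewis acidic medium can ionise, and the second ionisation takes place next to an aryl-substituted ring that can itself open.
- In comparison, the chosen strategy introduces the two aryl groups at different times with different protection and derives all core stereochemistry from one catalytic reduction.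

Key step: step 9

## Route

Step 1
Reactants: 1 1-(4-hydroxy-3,5-dimethoxyphenyl)ethan-1-one (acetosyringone)
Product: 2 1-[4-(benzyloxy)-3,5-dimethoxyphenyl]ethan-1-one
Conditions: BnBr, K2CO3, DMF, 60 °C
Reagents that add atoms: benzyl bromide BrCc1ccccc1
Why: Williamson etherification of the phenoxide; benzyl survives the enolate, hydride, osmium and Grignard steps and is later removed by hydrogenolysis when no other benzyl-type group is present.

Step 2
Reactants: 2 1-[4-(benzyloxy)-3,5-dimethoxyphenyl]ethan-1-one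
Product: 3 methyl 3-[4-(benzyloxy)-3,5-dimethoxyphenyl]-3-oxopropanoate
Conditions: NaH, (MeO)2CO, toluene, reflux; AcOH quench
Reagents that add atoms: dimethyl carbonate COC(=O)OC
Why: Crossed Claisen condensation of the methyl ketone enolate with a carbonate that cannot enolise; deprotonation of the β-keto ester makes it irreversible.

Step 3
Reactants: 3 methyl 3-[4-(benzyloxy)-3,5-dimethoxyphenyl]-3-oxopropanoate
Product: 4 methyl (3R)-3-[4-(benzyloxy)-3,5-dimethoxyphenyl]-3-hydroxypropanoate
Conditions: RuCl(p-cymene)[(R,R)-TsDPEN] (1 mol%), HCO2H/Et3N (5:2), 40 °C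
Reagents that add atoms: none
Why: Noyori–Ikariya asymmetric transfer hydrogenation of an aryl ketone; the contact between the aryl ring and the cymene ligand fixes the face, and the (R,R) ligand should give the (R) carbinol, the future C7. Benzyl ether and ester are inert to the ruthenium hydride.

Step 4
Reactants: 5 (2Z)-but-2-ene-1,4-diol
Product: 6 (2Z)-4-hydroxybut-2-en-1-yl acetate
Conditions: Ac2O (0.3 equiv), Et3N, DMAP (cat.), CH2Cl2, 0 °C
Reagents that add atoms: acetic anhydride CC(=O)OC(C)=O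
Why: Mono-acetylation made selective by a threefold excess of the cheap diol; acetate resists the acid of step 6 and leaves together with the methyl ester in step 7.

Step 5
Reactants: 6 (2Z)-4-hydroxybut-2-en-1-yl acetate
Product: 7 (2Z)-4-acetoxybut-2-en-1-yl 2,2,2-trichloroacetimidate
Conditions: Cl3CCN, DBU (cat.), CH2Cl2, 0 °C
Reagents that add atoms: trichloroacetonitrile ClC(Cl)(Cl)C#N
Why: Base-catalysed addition of the alcohol to the nitrile; the imidate is used crude and cold so that it does not rearrange.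

Step 6
Reactants: 4 methyl (3R)-3-[4-(benzyloxy)-3,5-dimethoxyphenyl]-3-hydroxypropanoate; 7 (2Z)-4-acetoxybut-2-en-1-yl 2,2,2-trichloroacetimidate
Product: 8 methyl (3R)-3-{[(2Z)-4-acetoxybut-2-en-1-yl]oxy}-3-[4-(benzyloxy)-3,5-dimethoxyphenyl]propanoate
Conditions: TfOH (5 mol%), CH2Cl2/cyclohexane (1:2), 0 °C
Reagents that add atoms: none
Why: Acid-catalysed O-alkylation of an alcohol with an allylic trichloroacetimidate; without base, retro-aldol and E1cB loss of the β-oxygen are excluded. The C7–O bond is not broken, so C7 keeps its configuration, and the primary allyl terminus reacts with the Z geometry retained.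

Step 7
Reactants: 8 methyl (3R)-3-{[(2Z)-4-acetoxybut-2-en-1-yl]oxy}-3-[4-(benzyloxy)-3,5-dimethoxyphenyl]propanoate
Product: 9 (3R)-3-[4-(benzyloxy)-3,5-dimethoxyphenyl]-3-{[(2Z)-4-hydroxybut-2-en-1-yl]oxy}propanoic acid
Conditions: LiOH, THF/MeOH/H2O, 0 °C; 1 M HCl to pH 3
Reagents that add atoms: lithium hydroxide [Li+].[OH-]
Why: Saponification of both esters in one operation; once the carboxylate has formed, C8–H is no longer acidic enough for β-elimination.

Step 8
Reactants: 9 (3R)-3-[4-(benzyloxy)-3,5-dimethoxyphenyl]-3-{[(2Z)-4-hydroxybut-2-en-1-yl]oxy}propanoic acid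
Product: 11 (4R,7Z)-4-[4-(benzyloxy)-3,5-dimethoxyphenyl]-3,4,6,9-tetrahydro-2H-1,5-dioxonin-2-one, via mixed anhydride 10 (not isolated)
Conditions: 2,4,6-Cl3C6H2COCl, Et3N, THF, rt; then slow addition to DMAP, toluene, 90 °C (1 mM)
Reagents that add atoms: none
Why: Yamaguchi macrolactonisation under high dilution; the Z alkene and the ring oxygen remove transannular hydrogens and pre-organise the chain, which makes the nine-membered ring accessible.

Step 9
Reactants: 11 (4R,7Z)-4-[4-(benzyloxy)-3,5-dimethoxyphenyl]-3,4,6,9-tetrahydro-2H-1,5-dioxonin-2-one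
Product: 14 (2R,3R,4S)-2-[4-(benzyloxy)-3,5-dimethoxyphenyl]-4-ethenyloxolane-3-carboxylic acid, via silyl ketene acetal 12 (not isolated), via trimethylsilyl ester 13 (not isolated)
Conditions: Me3SiCl/Et3N (premixed), THF, −78 °C; KN(SiMe3)2 (toluene), −78 °C; then rt to 65 °C; 1 M HCl
Reagents that add atoms: none
Why: Ireland–Claisen ring contraction: KN(SiMe3)2 deprotonates C8 of 11 and the Me3SiCl already present traps the enolate at −78 °C as ketene acetal 12, in which the ring holds C7 cis to the ring ester oxygen; on warming, 12 undergoes a concerted suprafacial [3,3] shift that forms C8–C8' and breaks the allylic O–CH2 bond, giving silyl ester 13 and, after acid hydrolysis, acid 14. The closest known reaction type is the ester-enolate Claisen ring contraction of unsaturated medium and large lactones to 2-vinylcycloalkane- and 4-vinyltetrahydrofuran-carboxylic acids. The tetrahydrofuran ring (C7, O, C9', C8', C8) closes in the same event, formally a 5-(enolexo)-exo-trig closure realised as a pericyclic bond shift. C8 and C8' are set together by the boat geometry that the three-atom C7–O–C9' tether enforces: with C7 cis on the ketene acetal and C9' cis on the Z alkene, C7 eclipses C9', the two hydrogens eclipse and C9 eclipses C7', so carboxyl and vinyl come out cis. Their sense relative to C7 (R) follows from the aryl group taking the exo, pseudo-equatorial site of the bicyclic transition state, trans to C9, so the chirality set in step 3 is relayed to both new centres. The step needs silylation to outrun β-elimination of the C7 oxygen from the enolate; the in situ quench at −78 °C is there to secure this.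

Step 10
Reactants: 14 (2R,3R,4S)-2-[4-(benzyloxy)-3,5-dimethoxyphenyl]-4-ethenyloxolane-3-carboxylic acid
Product: 15 {(2R,3S,4S)-2-[4-(benzyloxy)-3,5-dimethoxyphenyl]-4-ethenyloxolan-3-yl}methanol
Conditions: LiAlH4, THF, 0 °C to rt
Reagents that add atoms: none
Why: Hydride reduction of the acid to the C9 alcohol without enolisation, so C8 is not touched; vinyl group and benzyl ether are inert.

Step 11
Reactants: 15 {(2R,3S,4S)-2-[4-(benzyloxy)-3,5-dimethoxyphenyl]-4-ethenyloxolan-3-yl}methanol
Product: 17 (3aS,4R,6aS)-4-[4-(benzyloxy)-3,5-dimethoxyphenyl]tetrahydro-1H,3H-furo[3,4-c]furan-1-ol (both anomers), via hydroxy aldehyde 16 (not isolated)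
Conditions: OsO4 (2 mol%), NaIO4, 2,6-lutidine, dioxane/H2O (3:1), rt
Reagents that add atoms: osmium tetroxide O=[Os](=O)(=O)=O; sodium periodate [Na+].[O-]I(=O)(=O)=O
Why: Lemieux–Johnson cleavage of the terminal alkene to the C7' aldehyde, which lies cis to the C9 hydroxymethyl group and closes at once to the bicyclic lactol; osmium and periodate are used instead of ozone to spare the electron-rich arene.

Step 12
Reactants: 18 4-bromo-2,6-dimethoxyphenol
Product: 19 (4-bromo-2,6-dimethoxyphenoxy)tri(propan-2-yl)silane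
Conditions: TIPSOTf, 2,6-lutidine, CH2Cl2, 0 °C to rt
Reagents that add atoms: tri(propan-2-yl)silyl trifluoromethanesulfonate CC(C)[Si](C(C)C)(C(C)C)OS(=O)(=O)C(F)(F)F
Why: Silylation of a hindered phenol with the reactive triflate; the silyl ether tolerates Grignard formation and the acid of step 14 and is orthogonal to the benzyl ether of ring C.

Step 13
Reactants: 17 (3aS,4R,6aS)-4-[4-(benzyloxy)-3,5-dimethoxyphenyl]tetrahydro-1H,3H-furo[3,4-c]furan-1-ol; 19 (4-bromo-2,6-dimethoxyphenoxy)tri(propan-2-yl)silane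
Product: 21 {(3S,4S,5R)-5-[4-(benzyloxy)-3,5-dimethoxyphenyl]-4-(hydroxymethyl)oxolan-3-yl}{3,5-dimethoxy-4-[tri(propan-2-yl)silyloxy]phenyl}methanol (both carbinol epimers), via arylmagnesium bromide 20 (not isolated)
Conditions: 19 (3.5 equiv), Mg, LiCl, THF, 45 °C; then 17, THF, 0 °C to rt; aq NH4Cl
Reagents that add atoms: none
Why: Grignard addition to the open hydroxy aldehyde form of a lactol; the first equivalent deprotonates the lactol and the next forms the C7'–aryl bond. C7' forms as an epimer mixture, which is of no consequence because it becomes planar in step 14.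

Step 14
Reactants: 21 {(3S,4S,5R)-5-[4-(benzyloxy)-3,5-dimethoxyphenyl]-4-(hydroxymethyl)oxolan-3-yl}{3,5-dimethoxy-4-[tri(propan-2-yl)silyloxy]phenyl}methanol
Product: 22 (1R,3aS,4R,6aS)-1-[4-(benzyloxy)-3,5-dimethoxyphenyl]-4-{3,5-dimethoxy-4-[tri(propan-2-yl)silyloxy]phenyl}tetrahydro-1H,3H-furo[3,4-c]furan
Conditions: CSA (20 mol%), 4 Å MS, CH2Cl2, 0 °C; Et3N quench
Reagents that add atoms: none
Why: Acid-catalysed cyclodehydration through the C7' benzylic cation (SN1), captured by the C9 hydroxyl in a 5-exo closure; both epimers of 21 converge on the same cation. The aryl group should take the exo side of the forming cis-fused bicycle, as it does when quinone methides close to furofurans, and the base quench at full conversion prevents later equilibration.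

Step 15
Reactants: 22 (1R,3aS,4R,6aS)-1-[4-(benzyloxy)-3,5-dimethoxyphenyl]-4-{3,5-dimethoxy-4-[tri(propan-2-yl)silyloxy]phenyl}tetrahydro-1H,3H-furo[3,4-c]furan
Product: 23 4-{(1R,3aS,4R,6aS)-4-[4-(benzyloxy)-3,5-dimethoxyphenyl]tetrahydro-1H,3H-furo[3,4-c]furan-1-yl}-2,6-dimethoxyphenol
Conditions: Bu4NF, THF, 0 °C; aq NH4Cl
Reagents that add atoms: none
Why: Fluoride cleaves the aryl silyl ether and leaves the benzyl ether, which frees the ring D phenol alone.

Step 16
Reactants: 23 4-{(1R,3aS,4R,6aS)-4-[4-(benzyloxy)-3,5-dimethoxyphenyl]tetrahydro-1H,3H-furo[3,4-c]furan-1-yl}-2,6-dimethoxyphenol; 24 (4S)-4-benzyl-3-(chloroacetyl)-1,3-oxazolidin-2-one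
Product: 25 (4S)-4-benzyl-3-{[4-(4-[4-(benzyloxy)-3,5-dimethoxyphenyl]furofuran-1-yl)-2,6-dimethoxyphenoxy]acetyl}-1,3-oxazolidin-2-one
Conditions: K2CO3, NaI (cat.), acetone, 40 °C
Reagents that add atoms: none
Why: Williamson alkylation of the phenoxide at the primary, carbonyl-activated carbon (iodide formed in situ); the hindered phenoxide prefers this SN2 reaction to attack on the imide carbonyl.

Step 17
Reactants: 26 4-hydroxy-3-methoxybenzaldehyde (vanillin)
Product: 27 3-methoxy-4-[tri(propan-2-yl)silyloxy]benzaldehyde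
Conditions: TIPSCl, imidazole, DMF, rt
Reagents that add atoms: chlorotri(propan-2-yl)silane CC(C)[Si](Cl)(C(C)C)C(C)C
Why: Standard silylation of a phenol; a silyl ether is needed on rings A and E because it survives the hydrogenolysis of step 22 and leaves in the final fluoride step.

Step 18
Reactants: 25 (4S)-4-benzyl-3-{[4-(4-[4-(benzyloxy)-3,5-dimethoxyphenyl]furofuran-1-yl)-2,6-dimethoxyphenoxy]acetyl}-1,3-oxazolidin-2-one; 27 3-methoxy-4-[tri(propan-2-yl)silyloxy]benzaldehyde
Product: 29 syn aldol adduct of unit E: (4S)-4-benzyl-3-[(2S,3R)-3-hydroxy-3-{3-methoxy-4-[tri(propan-2-yl)silyloxy]phenyl}-2-(ring D aryloxy)propanoyl]-1,3-oxazolidin-2-one, via boron enolate 28 (not isolated)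
Conditions: Bu2BOTf, iPr2NEt, CH2Cl2, −78 to 0 °C; 27, −78 to 0 °C; pH 7 buffer, MeOH, H2O2
Reagents that add atoms: none
Why: Evans syn aldol: the Z dibutylboron enolate reacts through a closed chair transition state on the face away from the benzyl group of the (S) auxiliary, giving the (2S,3R) adduct. This sets C8 of unit E as needed and C7 as the threo epimer, which step 19 corrects.

Step 19
Reactants: 29 syn aldol adduct of unit E
Product: 30 (4S)-4-benzyl-3-[(2S,3S)-3-{3-methoxy-4-[tri(propan-2-yl)silyloxy]phenyl}-3-(4-nitrobenzoyloxy)-2-(ring D aryloxy)propanoyl]-1,3-oxazolidin-2-one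
Conditions: PPh3, DIAD, 4-O2NC6H4CO2H, THF, 0 °C to rt
Reagents that add atoms: 4-nitrobenzoic acid OC(=O)c1ccc(cc1)[N+](=O)[O-]
Why: Mitsunobu inversion: the carboxylate displaces the oxyphosphonium group by SN2 and turns C7 of unit E to the erythro configuration. The imide α-hydrogen lies in the plane of the carbonyl group, which should slow the competing elimination.

Step 20
Reactants: 30 (4S)-4-benzyl-3-[(2S,3S)-3-{3-methoxy-4-[tri(propan-2-yl)silyloxy]phenyl}-3-(4-nitrobenzoyloxy)-2-(ring D aryloxy)propanoyl]-1,3-oxazolidin-2-one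
Product: 31 (1S,2R)-2-[4-(4-[4-(benzyloxy)-3,5-dimethoxyphenyl]furofuran-1-yl)-2,6-dimethoxyphenoxy]-1-{3-methoxy-4-[tri(propan-2-yl)silyloxy]phenyl}propane-1,3-diol
Conditions: LiBH4, THF/MeOH, 0 °C to rt
Reagents that add atoms: none
Why: Borohydride reduces the exocyclic imide carbonyl to the C9 alcohol and cleaves the nitrobenzoate; no enolate forms, so C8 is kept, and the silyl ether, benzyl ether and furofuran are inert.

Step 21
Reactants: 31 (1S,2R)-2-[4-(4-[4-(benzyloxy)-3,5-dimethoxyphenyl]furofuran-1-yl)-2,6-dimethoxyphenoxy]-1-{3-methoxy-4-[tri(propan-2-yl)silyloxy]phenyl}propane-1,3-diol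
Product: 32 bis-TBS ether of 31 at O7 and O9 of unit E
Conditions: TBSOTf, 2,6-lutidine, CH2Cl2, −78 to 0 °C
Reagents that add atoms: tert-butyldimethylsilyl trifluoromethanesulfonate CC(C)(C)[Si](C)(C)OS(=O)(=O)C(F)(F)F
Why: Silylation of both hydroxyls makes unit E inert to the boron enolate and Mitsunobu chemistry of steps 30 and 31 and puts it on the same fluoride-labile footing as unit A.

Step 22
Reactants: 32 bis-TBS ether of 31
Product: 33 ring C phenol: 4-{furofuran-1-yl}-2,6-dimethoxyphenol carrying silylated unit E on ring D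
Conditions: H2 (1 atm), Pd/C (10%), EtOAc, rt
Reagents that add atoms: none
Why: Hydrogenolysis of the only aryl benzyl ether; under neutral conditions the cyclic benzylic ethers of the core and the benzylic silyl ether react much more slowly.

Step 23
Reactants: 33 ring C phenol; 24 (4S)-4-benzyl-3-(chloroacetyl)-1,3-oxazolidin-2-one
Product: 34 ring C aryloxyacetyl imide: (4S)-4-benzyl-3-[(ring C aryloxy)acetyl]-1,3-oxazolidin-2-one carrying silylated unit E on ring D
Conditions: K2CO3, NaI (cat.), acetone, 40 °C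
Reagents that add atoms: none
Why: Williamson alkylation as in step 16; the guaiacyl silyl ether of ring E is stable to carbonate in acetone.

Step 24
Reactants: 35 4-bromo-2-methoxyphenol; 36 (4R)-4-benzyl-3-(chloroacetyl)-1,3-oxazolidin-2-one
Product: 37 (4R)-4-benzyl-3-[(4-bromo-2-methoxyphenoxy)acetyl]-1,3-oxazolidin-2-one
Conditions: K2CO3, NaI (cat.), acetone, 40 °C
Reagents that add atoms: none
Why: Williamson alkylation; the bromine marks the carbon of ring B that becomes the aldehyde in step 29.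

Step 25
Reactants: 37 (4R)-4-benzyl-3-[(4-bromo-2-methoxyphenoxy)acetyl]-1,3-oxazolidin-2-one; 27 3-methoxy-4-[tri(propan-2-yl)silyloxy]benzaldehyde
Product: 39 (4R)-4-benzyl-3-[(2R,3S)-2-(4-bromo-2-methoxyphenoxy)-3-hydroxy-3-{3-methoxy-4-[tri(propan-2-yl)silyloxy]phenyl}propanoyl]-1,3-oxazolidin-2-one, via boron enolate 38 (not isolated)
Conditions: Bu2BOTf, iPr2NEt, CH2Cl2, −78 to 0 °C; 27, −78 to 0 °C; pH 7 buffer, MeOH, H2O2
Reagents that add atoms: none
Why: Evans syn aldol in the mirror-image series; the (R) auxiliary gives the (2R,3S) adduct and so sets C8 of unit A.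

Step 26
Reactants: 39 syn aldol adduct of unit A
Product: 40 (4R)-4-benzyl-3-[(2R,3R)-2-(4-bromo-2-methoxyphenoxy)-3-{3-methoxy-4-[tri(propan-2-yl)silyloxy]phenyl}-3-(4-nitrobenzoyloxy)propanoyl]-1,3-oxazolidin-2-one
Conditions: PPh3, DIAD, 4-O2NC6H4CO2H, THF, 0 °C to rt
Reagents that add atoms: 4-nitrobenzoic acid OC(=O)c1ccc(cc1)[N+](=O)[O-]
Why: Mitsunobu inversion at C7 of unit A, as in step 19, to reach the erythro series.

Step 27
Reactants: 40 nitrobenzoate of unit A
Product: 41 (1R,2S)-2-(4-bromo-2-methoxyphenoxy)-1-{3-methoxy-4-[tri(propan-2-yl)silyloxy]phenyl}propane-1,3-diol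
Conditions: LiBH4, THF/MeOH, 0 °C to rt
Reagents that add atoms: none
Why: Reductive removal of auxiliary and nitrobenzoate as in step 20; the aryl bromide is not reduced by borohydride.

Step 28
Reactants: 41 (1R,2S)-2-(4-bromo-2-methoxyphenoxy)-1-{3-methoxy-4-[tri(propan-2-yl)silyloxy]phenyl}propane-1,3-diol
Product: 42 bis-TBS ether of 41
Conditions: TBSOTf, 2,6-lutidine, CH2Cl2, −78 to 0 °C
Reagents that add atoms: tert-butyldimethylsilyl trifluoromethanesulfonate CC(C)(C)[Si](C)(C)OS(=O)(=O)C(F)(F)F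
Why: Silyl protection of both hydroxyls before organolithium and boron enolate chemistry.

Step 29
Reactants: 42 bis-TBS ether of 41
Product: 44 4-{[(1R,2S)-1,3-bis(tert-butyldimethylsilyloxy)-1-{3-methoxy-4-[tri(propan-2-yl)silyloxy]phenyl}propan-2-yl]oxy}-3-methoxybenzaldehyde, via aryllithium 43 (not isolated)
Conditions: n-BuLi, THF, −78 °C; DMF, −78 °C to rt; aq NH4Cl
Reagents that add atoms: N,N-dimethylformamide CN(C)C=O
Why: Bromine–lithium exchange followed by formylation (Bouveault type); exchange at −78 °C is faster than any deprotonation, and silyl and aryl ethers are inert.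

Step 30
Reactants: 34 ring C aryloxyacetyl imide; 44 aldehyde carrying unit A
Product: 46 syn aldol adduct of unit B: (2S,3R)-3-hydroxy imide on ring C with ring B carrying silylated unit A, via boron enolate 45 (not isolated)
Conditions: Bu2BOTf, iPr2NEt, CH2Cl2, −78 to 0 °C; 44, −78 to 0 °C; pH 7 buffer, MeOH, H2O2
Reagents that add atoms: none
Why: Evans syn aldol; the (S) auxiliary controls the new centres because all other stereocentres are remote, giving C8 of unit B as needed and C7 as the threo epimer. All other hydroxyls are silylated, so only the imide reacts.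

Step 31
Reactants: 46 syn aldol adduct of unit B
Product: 47 (2S,3S)-3-(4-nitrobenzoyloxy) imide of unit B
Conditions: PPh3, DIAD, 4-O2NC6H4CO2H, THF, 0 °C to rt
Reagents that add atoms: 4-nitrobenzoic acid OC(=O)c1ccc(cc1)[N+](=O)[O-]
Why: Mitsunobu inversion at the only free hydroxyl, C7 of unit B, to reach the erythro series.

Step 32
Reactants: 47 nitrobenzoate of unit B
Product: 48 target silylated on O7 and O9 of units A and E (TBS) and on the phenols of rings A and E (TIPS)
Conditions: LiBH4, THF/MeOH, 0 °C to rt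
Reagents that add atoms: none
Why: Reductive removal of auxiliary and nitrobenzoate as in step 20, which frees the C7 and C9 hydroxyls of unit B.

Step 33
Reactants: 48 hexasilyl ether
Product: 49 target CNP0316493.2
Conditions: Bu4NF, AcOH, THF, 0 °C to rt
Reagents that add atoms: none
Why: Fluoride-mediated cleavage of four alkyl and two aryl silyl ethers; the acetic acid buffer keeps the phenols protonated, and no acid strong enough to ionise the benzylic alcohols or the furofuran is present.

## Compound list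

1 | 1-(4-hydroxy-3,5-dimethoxyphenyl)ethan-1-one (acetosyringone) | CC(=O)c1cc(OC)c(O)c(OC)c1 | starting material
2 | 1-[4-(benzyloxy)-3,5-dimethoxyphenyl]ethan-1-one | CC(=O)c1cc(OC)c(OCc2ccccc2)c(OC)c1 | intermediate
3 | methyl 3-[4-(benzyloxy)-3,5-dimethoxyphenyl]-3-oxopropanoate | COC(=O)CC(=O)c1cc(OC)c(OCc2ccccc2)c(OC)c1 | intermediate
4 | methyl (3R)-3-[4-(benzyloxy)-3,5-dimethoxyphenyl]-3-hydroxypropanoate | COC(=O)C[C@@H](O)c1cc(OC)c(OCc2ccccc2)c(OC)c1 | intermediate
5 | (2Z)-but-2-ene-1,4-diol | OC/C=C\CO | starting material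
6 | (2Z)-4-hydroxybut-2-en-1-yl acetate | CC(=O)OC/C=C\CO | intermediate
7 | (2Z)-4-acetoxybut-2-en-1-yl 2,2,2-trichloroacetimidate | CC(=O)OC/C=C\COC(=N)C(Cl)(Cl)Cl | intermediate
8 | methyl (3R)-3-{[(2Z)-4-acetoxybut-2-en-1-yl]oxy}-3-[4-(benzyloxy)-3,5-dimethoxyphenyl]propanoate | COC(=O)C[C@@H](OC/C=C\COC(C)=O)c1cc(OC)c(OCc2ccccc2)c(OC)c1 | intermediate
9 | (3R)-3-[4-(benzyloxy)-3,5-dimethoxyphenyl]-3-{[(2Z)-4-hydroxybut-2-en-1-yl]oxy}propanoic acid | OC(=O)C[C@@H](OC/C=C\CO)c1cc(OC)c(OCc2ccccc2)c(OC)c1 | intermediate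
10 | mixed anhydride of 9 with 2,4,6-trichlorobenzoic acid (not isolated) | O=C(OC(=O)c1c(Cl)cc(Cl)cc1Cl)C[C@@H](OC/C=C\CO)c2cc(OC)c(OCc3ccccc3)c(OC)c2 | intermediate
11 | (4R,7Z)-4-[4-(benzyloxy)-3,5-dimethoxyphenyl]-3,4,6,9-tetrahydro-2H-1,5-dioxonin-2-one | COc1cc(cc(OC)c1OCc2ccccc2)[C@H]3CC(=O)OC/C=C\CO3 | intermediate
12 | (2E,4R,7Z)-4-[4-(benzyloxy)-3,5-dimethoxyphenyl]-2-(trimethylsilyloxy)-6,9-dihydro-4H-1,5-dioxonine, ketene acetal with C4 cis to O1 (not isolated) | COc1cc(cc(OC)c1OCc2ccccc2)[C@H]3/C=C(/O[Si](C)(C)C)OC/C=C\CO3 | intermediate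
13 | trimethylsilyl (2R,3R,4S)-2-[4-(benzyloxy)-3,5-dimethoxyphenyl]-4-ethenyloxolane-3-carboxylate (not isolated) | COc1cc(cc(OC)c1OCc2ccccc2)[C@@H]3OC[C@@H](C=C)[C@H]3C(=O)O[Si](C)(C)C | intermediate
14 | (2R,3R,4S)-2-[4-(benzyloxy)-3,5-dimethoxyphenyl]-4-ethenyloxolane-3-carboxylic acid (2,3-trans, 3,4-cis) | COc1cc(cc(OC)c1OCc2ccccc2)[C@@H]3OC[C@@H](C=C)[C@H]3C(=O)O | intermediate
15 | {(2R,3S,4S)-2-[4-(benzyloxy)-3,5-dimethoxyphenyl]-4-ethenyloxolan-3-yl}methanol | COc1cc(cc(OC)c1OCc2ccccc2)[C@@H]3OC[C@@H](C=C)[C@H]3CO | intermediate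
16 | (3S,4S,5R)-5-[4-(benzyloxy)-3,5-dimethoxyphenyl]-4-(hydroxymethyl)oxolane-3-carbaldehyde (not isolated) | COc1cc(cc(OC)c1OCc2ccccc2)[C@@H]3OC[C@@H](C=O)[C@H]3CO | intermediate
17 | (3aS,4R,6aS)-4-[4-(benzyloxy)-3,5-dimethoxyphenyl]tetrahydro-1H,3H-furo[3,4-c]furan-1-ol, both anomers | COc1cc(cc(OC)c1OCc2ccccc2)[C@@H]3OC[C@@H]4[C@H]3COC4O | intermediate
18 | 4-bromo-2,6-dimethoxyphenol | COc1cc(Br)cc(OC)c1O | starting material
19 | (4-bromo-2,6-dimethoxyphenoxy)tri(propan-2-yl)silane | COc1cc(Br)cc(OC)c1O[Si](C(C)C)(C(C)C)C(C)C | intermediate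
20 | {3,5-dimethoxy-4-[tri(propan-2-yl)silyloxy]phenyl}magnesium bromide (not isolated) | COc1cc([Mg]Br)cc(OC)c1O[Si](C(C)C)(C(C)C)C(C)C | intermediate
21 | {(3S,4S,5R)-5-[4-(benzyloxy)-3,5-dimethoxyphenyl]-4-(hydroxymethyl)oxolan-3-yl}{3,5-dimethoxy-4-[tri(propan-2-yl)silyloxy]phenyl}methanol, both carbinol epimers | COc1cc(cc(OC)c1OCc2ccccc2)[C@@H]3OC[C@@H](C(O)c4cc(OC)c(O[Si](C(C)C)(C(C)C)C(C)C)c(OC)c4)[C@H]3CO | intermediate
22 | (1R,3aS,4R,6aS)-1-[4-(benzyloxy)-3,5-dimethoxyphenyl]-4-{3,5-dimethoxy-4-[tri(propan-2-yl)silyloxy]phenyl}tetrahydro-1H,3H-furo[3,4-c]furan | COc1cc(cc(OC)c1OCc2ccccc2)[C@@H]3OC[C@@H]4[C@H]3CO[C@H]4c5cc(OC)c(O[Si](C(C)C)(C(C)C)C(C)C)c(OC)c5 | intermediate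
23 | 4-{(1R,3aS,4R,6aS)-4-[4-(benzyloxy)-3,5-dimethoxyphenyl]tetrahydro-1H,3H-furo[3,4-c]furan-1-yl}-2,6-dimethoxyphenol | COc1cc(cc(OC)c1OCc2ccccc2)[C@@H]3OC[C@@H]4[C@H]3CO[C@H]4c5cc(OC)c(O)c(OC)c5 | intermediate
24 | (4S)-4-benzyl-3-(chloroacetyl)-1,3-oxazolidin-2-one | ClCC(=O)N1[C@@H](Cc2ccccc2)COC1=O | starting material
25 | (4S)-4-benzyl-3-{[4-(4-[4-(benzyloxy)-3,5-dimethoxyphenyl]furofuran-1-yl)-2,6-dimethoxyphenoxy]acetyl}-1,3-oxazolidin-2-one | COc1cc(cc(OC)c1OCc2ccccc2)[C@@H]3OC[C@@H]4[C@H]3CO[C@H]4c5cc(OC)c(OCC(=O)N6[C@@H](Cc7ccccc7)COC6=O)c(OC)c5 | intermediate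
26 | 4-hydroxy-3-methoxybenzaldehyde (vanillin) | COc1cc(C=O)ccc1O | starting material
27 | 3-methoxy-4-[tri(propan-2-yl)silyloxy]benzaldehyde | COc1cc(C=O)ccc1O[Si](C(C)C)(C(C)C)C(C)C | intermediate
28 | Z dibutylboron enolate of 25, aryloxy cis to O–B (not isolated) | COc1cc(cc(OC)c1OCc2ccccc2)[C@@H]3OC[C@@H]4[C@H]3CO[C@H]4c5cc(OC)c(O/C=C(\OB(CCCC)CCCC)N6[C@@H](Cc7ccccc7)COC6=O)c(OC)c5 | intermediate
29 | syn aldol adduct of unit E: (4S)-4-benzyl-3-[(2S,3R)-3-hydroxy-3-{3-methoxy-4-[tri(propan-2-yl)silyloxy]phenyl}-2-(ring D aryloxy)propanoyl]-1,3-oxazolidin-2-one | COc1cc(cc(OC)c1OCc2ccccc2)[C@@H]3OC[C@@H]4[C@H]3CO[C@H]4c5cc(OC)c(O[C@H](C(=O)N6[C@@H](Cc7ccccc7)COC6=O)[C@H](O)c8ccc(O[Si](C(C)C)(C(C)C)C(C)C)c(OC)c8)c(OC)c5 | intermediate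
30 | (2S,3S)-3-(4-nitrobenzoyloxy) analogue of 29, C3 inverted | COc1cc(cc(OC)c1OCc2ccccc2)[C@@H]3OC[C@@H]4[C@H]3CO[C@H]4c5cc(OC)c(O[C@H](C(=O)N6[C@@H](Cc7ccccc7)COC6=O)[C@@H](OC(=O)c9ccc(cc9)[N+](=O)[O-])c8ccc(O[Si](C(C)C)(C(C)C)C(C)C)c(OC)c8)c(OC)c5 | intermediate
31 | (1S,2R)-2-[4-(4-[4-(benzyloxy)-3,5-dimethoxyphenyl]furofuran-1-yl)-2,6-dimethoxyphenoxy]-1-{3-methoxy-4-[tri(propan-2-yl)silyloxy]phenyl}propane-1,3-diol (erythro unit E) | COc1cc(cc(OC)c1OCc2ccccc2)[C@@H]3OC[C@@H]4[C@H]3CO[C@H]4c5cc(OC)c(O[C@H](CO)[C@@H](O)c6ccc(O[Si](C(C)C)(C(C)C)C(C)C)c(OC)c6)c(OC)c5 | intermediate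
32 | 1,3-bis-O-TBS ether of 31 | COc1cc(cc(OC)c1OCc2ccccc2)[C@@H]3OC[C@@H]4[C@H]3CO[C@H]4c5cc(OC)c(O[C@H](CO[Si](C)(C)C(C)(C)C)[C@@H](O[Si](C)(C)C(C)(C)C)c6ccc(O[Si](C(C)C)(C(C)C)C(C)C)c(OC)c6)c(OC)c5 | intermediate
33 | ring C phenol: 32 without the benzyl group | COc1cc(cc(OC)c1O)[C@@H]3OC[C@@H]4[C@H]3CO[C@H]4c5cc(OC)c(O[C@H](CO[Si](C)(C)C(C)(C)C)[C@@H](O[Si](C)(C)C(C)(C)C)c6ccc(O[Si](C(C)C)(C(C)C)C(C)C)c(OC)c6)c(OC)c5 | intermediate
34 | ring C aryloxyacetyl imide: 33 with OCH2C(=O)-[(4S)-4-benzyl-2-oxo-1,3-oxazolidin-3-yl] on ring C | COc1cc(cc(OC)c1OCC(=O)N2[C@@H](Cc7ccccc7)COC2=O)[C@@H]3OC[C@@H]4[C@H]3CO[C@H]4c5cc(OC)c(O[C@H](CO[Si](C)(C)C(C)(C)C)[C@@H](O[Si](C)(C)C(C)(C)C)c6ccc(O[Si](C(C)C)(C(C)C)C(C)C)c(OC)c6)c(OC)c5 | intermediate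
35 | 4-bromo-2-methoxyphenol | COc1cc(Br)ccc1O | starting material
36 | (4R)-4-benzyl-3-(chloroacetyl)-1,3-oxazolidin-2-one | ClCC(=O)N1[C@H](Cc2ccccc2)COC1=O | starting material
37 | (4R)-4-benzyl-3-[(4-bromo-2-methoxyphenoxy)acetyl]-1,3-oxazolidin-2-one | COc1cc(Br)ccc1OCC(=O)N2[C@H](Cc3ccccc3)COC2=O | intermediate
38 | Z dibutylboron enolate of 37 (not isolated) | COc1cc(Br)ccc1O/C=C(\OB(CCCC)CCCC)N2[C@H](Cc3ccccc3)COC2=O | intermediate
39 | (4R)-4-benzyl-3-[(2R,3S)-2-(4-bromo-2-methoxyphenoxy)-3-hydroxy-3-{3-methoxy-4-[tri(propan-2-yl)silyloxy]phenyl}propanoyl]-1,3-oxazolidin-2-one | COc1cc(Br)ccc1O[C@@H](C(=O)N2[C@H](Cc3ccccc3)COC2=O)[C@@H](O)c4ccc(O[Si](C(C)C)(C(C)C)C(C)C)c(OC)c4 | intermediate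
40 | (2R,3R)-3-(4-nitrobenzoyloxy) analogue of 39, C3 inverted | COc1cc(Br)ccc1O[C@@H](C(=O)N2[C@H](Cc3ccccc3)COC2=O)[C@H](OC(=O)c5ccc(cc5)[N+](=O)[O-])c4ccc(O[Si](C(C)C)(C(C)C)C(C)C)c(OC)c4 | intermediate
41 | (1R,2S)-2-(4-bromo-2-methoxyphenoxy)-1-{3-methoxy-4-[tri(propan-2-yl)silyloxy]phenyl}propane-1,3-diol (erythro unit A) | COc1cc(Br)ccc1O[C@@H](CO)[C@H](O)c2ccc(O[Si](C(C)C)(C(C)C)C(C)C)c(OC)c2 | intermediate
42 | 1,3-bis-O-TBS ether of 41 | COc1cc(Br)ccc1O[C@@H](CO[Si](C)(C)C(C)(C)C)[C@H](O[Si](C)(C)C(C)(C)C)c2ccc(O[Si](C(C)C)(C(C)C)C(C)C)c(OC)c2 | intermediate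
43 | aryllithium from 42, lithium in place of bromine (not isolated) | COc1cc([Li])ccc1O[C@@H](CO[Si](C)(C)C(C)(C)C)[C@H](O[Si](C)(C)C(C)(C)C)c2ccc(O[Si](C(C)C)(C(C)C)C(C)C)c(OC)c2 | intermediate
44 | 4-{[(1R,2S)-1,3-bis(tert-butyldimethylsilyloxy)-1-{3-methoxy-4-[tri(propan-2-yl)silyloxy]phenyl}propan-2-yl]oxy}-3-methoxybenzaldehyde | COc1cc(C=O)ccc1O[C@@H](CO[Si](C)(C)C(C)(C)C)[C@H](O[Si](C)(C)C(C)(C)C)c2ccc(O[Si](C(C)C)(C(C)C)C(C)C)c(OC)c2 | intermediate
45 | Z dibutylboron enolate of 34 (not isolated) | COc1cc(cc(OC)c1O/C=C(\OB(CCCC)CCCC)N2[C@@H](Cc7ccccc7)COC2=O)[C@@H]3OC[C@@H]4[C@H]3CO[C@H]4c5cc(OC)c(O[C@H](CO[Si](C)(C)C(C)(C)C)[C@@H](O[Si](C)(C)C(C)(C)C)c6ccc(O[Si](C(C)C)(C(C)C)C(C)C)c(OC)c6)c(OC)c5 | intermediate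
46 | syn aldol adduct of unit B: (2S,3R)-3-hydroxy-3-(ring B)-2-(ring C aryloxy)propanoyl imide of the (4S) auxiliary, ring B carrying silylated unit A, ring D carrying silylated unit E | COc1cc(cc(OC)c1O[C@H](C(=O)N2[C@@H](Cc3ccccc3)COC2=O)[C@H](O)c4ccc(O[C@@H](CO[Si](C)(C)C(C)(C)C)[C@H](O[Si](C)(C)C(C)(C)C)c5ccc(O[Si](C(C)C)(C(C)C)C(C)C)c(OC)c5)c(OC)c4)[C@@H]6OC[C@@H]7[C@H]6CO[C@H]7c8cc(OC)c(O[C@H](CO[Si](C)(C)C(C)(C)C)[C@@H](O[Si](C)(C)C(C)(C)C)c9ccc(O[Si](C(C)C)(C(C)C)C(C)C)c(OC)c9)c(OC)c8 | intermediate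
47 | (2S,3S)-3-(4-nitrobenzoyloxy) analogue of 46, C3 inverted | COc1cc(cc(OC)c1O[C@H](C(=O)N2[C@@H](Cc3ccccc3)COC2=O)[C@@H](OC(=O)c2ccc(cc2)[N+](=O)[O-])c4ccc(O[C@@H](CO[Si](C)(C)C(C)(C)C)[C@H](O[Si](C)(C)C(C)(C)C)c5ccc(O[Si](C(C)C)(C(C)C)C(C)C)c(OC)c5)c(OC)c4)[C@@H]6OC[C@@H]7[C@H]6CO[C@H]7c8cc(OC)c(O[C@H](CO[Si](C)(C)C(C)(C)C)[C@@H](O[Si](C)(C)C(C)(C)C)c9ccc(O[Si](C(C)C)(C(C)C)C(C)C)c(OC)c9)c(OC)c8 | intermediate
48 | target carrying TBS on O7 and O9 of units A and E and TIPS on the phenols of rings A and E; unit B diol free | COc1cc(cc(OC)c1O[C@H](CO)[C@@H](O)c4ccc(O[C@@H](CO[Si](C)(C)C(C)(C)C)[C@H](O[Si](C)(C)C(C)(C)C)c5ccc(O[Si](C(C)C)(C(C)C)C(C)C)c(OC)c5)c(OC)c4)[C@@H]6OC[C@@H]7[C@H]6CO[C@H]7c8cc(OC)c(O[C@H](CO[Si](C)(C)C(C)(C)C)[C@@H](O[Si](C)(C)C(C)(C)C)c9ccc(O[Si](C(C)C)(C(C)C)C(C)C)c(OC)c9)c(OC)c8 | intermediate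
49 | CNP0316493.2: (7R,8S,7'R,8'S)-syringaresinol core; ring C O-4 bound to C8 of erythro-(7S,8R) guaiacylglycerol unit B, whose O-4 is bound to C8 of erythro-(7R,8S) unit A; ring D O-4 bound to C8 of erythro-(7S,8R) unit E | COc1cc([C@@H](O)[C@H](CO)Oc2ccc([C@H](O)[C@@H](CO)Oc3c(OC)cc([C@@H]4OC[C@@H]5[C@H]4CO[C@H]5c4cc(OC)c(O[C@H](CO)[C@@H](O)c5ccc(O)c(OC)c5)c(OC)c4)cc3OC)cc2OC)ccc1O | target

## Step count and risks

Total step count: 33. Longest linear sequence: 23 steps (1 to 49 through steps 1–3, 6–11, 13–16, 18–23 and 30–33).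

Step 9 (key step).
- What may go wrong: β-elimination of the C7 ring oxygen from the enolate before it is silylated, which opens the ring to a cinnamate; or rearrangement through the boat with the aryl group on the concave side, which would give the 2,3-cis acid.
- Fallback (sets out from 3, comes back at 15): the same [3,3] bond formation is run in acyclic form on a dianion whose β-oxygen is an alkoxide and cannot leave.
  - Keto ester 3 is reduced with the enantiomeric catalyst RuCl(p-cymene)[(S,S)-TsDPEN] to methyl (3S)-3-[4-(benzyloxy)-3,5-dimethoxyphenyl]-3-hydroxypropanoate F1.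
  - Transesterification with (2Z)-4-(tert-butyldimethylsilyloxy)but-2-en-1-ol and Ti(OiPr)4 gives the allylic ester F2.
  - Its dianion (2.2 equiv LiN(iPr)2, THF, −78 °C to rt) rearranges through a chelated chair to the pentenoic acid F3, with C8 anti to the C7 hydroxyl and the same C8/C8' relation as in 14.
  - LiAlH4 gives the silyl ether diol F4.
  - CSA in MeOH/CH2Cl2 removes the silyl group (triol F5) and closes ring 1 through the C7 benzylic cation, which the C9' hydroxyl captures trans to the C8 substituent. This inverts C7 to R and should give 15.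

Step 8.
- What may go wrong: intermolecular esterification (diolide and oligomers) outruns closure of the strained nine-membered ring.
- Fallback (sets out from 4, comes back at 11): the ring is closed at the alkene instead. Hydroxy ester 4 is O-allylated with allyl 2,2,2-trichloroacetimidate and TfOH to methyl (3R)-3-(allyloxy)-3-[4-(benzyloxy)-3,5-dimethoxyphenyl]propanoate F6. Transesterification with allyl alcohol and Ti(OiPr)4 gives the allyl ester F7. Ring-closing metathesis with the second-generation Hoveyda–Grubbs catalyst in dilute toluene at 80 °C should give 11, the Z alkene being enforced by the ring size.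

Step 6.
- What may go wrong: acid ionises the electron-rich benzylic alcohol or the allylic imidate, leading to erosion of configuration at C7, elimination to the cinnamate, or scrambling of alkene geometry and regiochemistry.
- Fallback (sets out from 4, comes back at 11, bypassing steps 7 and 8): a base-mediated route on the carboxylate. Saponification of 4 (LiOH) gives (3R)-3-[4-(benzyloxy)-3,5-dimethoxyphenyl]-3-hydroxypropanoic acid F8. Its disodium salt (NaH, 2.1 equiv) is O-alkylated at the alkoxide with excess (2Z)-1,4-dichlorobut-2-ene to the chloro ether acid F9; the carboxylate alkoxide dianion resists retro-aldol and elimination. Cs2CO3 in DMF at high dilution closes the lactone by intramolecular carboxylate alkylation to 11.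

Step 14.
- What may go wrong: poor facial selectivity when the C7' cation is captured (endo aryl), or acid-induced equilibration at C7 and C7' after closure.
- Fallback (sets out from 17, comes back at 22): the aryl group is added to the intact bicycle. Lactol 17 is acetylated (Ac2O, pyridine) to the lactol acetate F10. Grignard reagent 20 is transmetallated with ZnBr2 to the arylzinc bromide F11. BF3·OEt2 ionises F10 to the bicyclic oxocarbenium ion, which F11 should attack on the convex face to give 22 directly.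

Step 19 (the same reaction recurs in steps 26 and 31 and carries the same risk).
- What may go wrong: elimination of the activated β-hydroxy imide to an α-aryloxy acrylimide, or partial ionisation at the benzylic carbon with incomplete inversion.
- Fallback (sets out from 29, comes back at 31): the auxiliary is removed before the inversion. LiBH4 reduces 29 to the threo diol F12. Excess 4-nitrobenzoic acid, PPh3 and DIAD esterify the primary hydroxyl and invert the secondary benzylic one, giving the bis(4-nitrobenzoate) F13. K2CO3 in MeOH then gives 31.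

## Further compounds

F1 | step 9 | methyl (3S)-3-[4-(benzyloxy)-3,5-dimethoxyphenyl]-3-hydroxypropanoate | COC(=O)C[C@H](O)c1cc(OC)c(OCc2ccccc2)c(OC)c1
F2 | step 9 | (2Z)-4-(tert-butyldimethylsilyloxy)but-2-en-1-yl (3S)-3-[4-(benzyloxy)-3,5-dimethoxyphenyl]-3-hydroxypropanoate | CC(C)(C)[Si](C)(C)OC/C=C\COC(=O)C[C@H](O)c1cc(OC)c(OCc2ccccc2)c(OC)c1
F3 | step 9 | (2R,3S)-2-{(S)-[4-(benzyloxy)-3,5-dimethoxyphenyl](hydroxy)methyl}-3-[(tert-butyldimethylsilyloxy)methyl]pent-4-enoic acid | OC(=O)[C@@H]([C@H](O)c1cc(OC)c(OCc2ccccc2)c(OC)c1)[C@H](C=C)CO[Si](C)(C)C(C)(C)C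
F4 | step 9 | (1S,2S,3S)-1-[4-(benzyloxy)-3,5-dimethoxyphenyl]-3-[(tert-butyldimethylsilyloxy)methyl]-2-(hydroxymethyl)pent-4-en-1-ol | OC[C@@H]([C@H](O)c1cc(OC)c(OCc2ccccc2)c(OC)c1)[C@H](C=C)CO[Si](C)(C)C(C)(C)C
F5 | step 9 | (1S,2S,3S)-1-[4-(benzyloxy)-3,5-dimethoxyphenyl]-2,3-bis(hydroxymethyl)pent-4-en-1-ol | OC[C@@H]([C@H](O)c1cc(OC)c(OCc2ccccc2)c(OC)c1)[C@H](C=C)CO
F6 | step 8 | methyl (3R)-3-(allyloxy)-3-[4-(benzyloxy)-3,5-dimethoxyphenyl]propanoate | COC(=O)C[C@@H](OCC=C)c1cc(OC)c(OCc2ccccc2)c(OC)c1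
F7 | step 8 | allyl (3R)-3-(allyloxy)-3-[4-(benzyloxy)-3,5-dimethoxyphenyl]propanoate | C=CCOC(=O)C[C@@H](OCC=C)c1cc(OC)c(OCc2ccccc2)c(OC)c1
F8 | step 6 | (3R)-3-[4-(benzyloxy)-3,5-dimethoxyphenyl]-3-hydroxypropanoic acid | OC(=O)C[C@@H](O)c1cc(OC)c(OCc2ccccc2)c(OC)c1
F9 | step 6 | (3R)-3-[4-(benzyloxy)-3,5-dimethoxyphenyl]-3-{[(2Z)-4-chlorobut-2-en-1-yl]oxy}propanoic acid | OC(=O)C[C@@H](OC/C=C\CCl)c1cc(OC)c(OCc2ccccc2)c(OC)c1
F10 | step 14 | (3aS,4R,6aS)-4-[4-(benzyloxy)-3,5-dimethoxyphenyl]tetrahydro-1H,3H-furo[3,4-c]furan-1-yl acetate, both anomers | COc1cc(cc(OC)c1OCc2ccccc2)[C@@H]3OC[C@@H]4[C@H]3COC4OC(C)=O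
F11 | step 14 | {3,5-dimethoxy-4-[tri(propan-2-yl)silyloxy]phenyl}zinc bromide | COc1cc([Zn]Br)cc(OC)c1O[Si](C(C)C)(C(C)C)C(C)C
F12 | step 19 | (1R,2R)-2-[4-(4-[4-(benzyloxy)-3,5-dimethoxyphenyl]furofuran-1-yl)-2,6-dimethoxyphenoxy]-1-{3-methoxy-4-[tri(propan-2-yl)silyloxy]phenyl}propane-1,3-diol (threo) | COc1cc(cc(OC)c1OCc2ccccc2)[C@@H]3OC[C@@H]4[C@H]3CO[C@H]4c5cc(OC)c(O[C@H](CO)[C@H](O)c6ccc(O[Si](C(C)C)(C(C)C)C(C)C)c(OC)c6)c(OC)c5
F13 | step 19 | 1,3-bis(4-nitrobenzoate) of the (1S,2R) erythro diol 31 | COc1cc(cc(OC)c1OCc2ccccc2)[C@@H]3OC[C@@H]4[C@H]3CO[C@H]4c5cc(OC)c(O[C@H](COC(=O)c7ccc(cc7)[N+](=O)[O-])[C@@H](OC(=O)c8ccc(cc8)[N+](=O)[O-])c6ccc(O[Si](C(C)C)(C(C)C)C(C)C)c(OC)c6)c(OC)c5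
A1 | alternative 1 | bis(erythro 2-aryloxy-3-hydroxy thioester) on the syringaresinol core | COc1cc(ccc1OCc2ccccc2)[C@H](O)[C@@H](C(=O)SCC)Oc3c(OC)cc(cc3OC)[C@@H]4OC[C@@H]5[C@H]4CO[C@H]5c6cc(OC)c(O[C@H](C(=O)SCC)[C@@H](O)c7ccc(OCc8ccccc8)c(OC)c7)c(OC)c6
A2 | alternative 1 | (7R,8S,7'R,8'S)-syringaresinol, the core bisphenol | COc1cc(cc(OC)c1O)[C@@H]2OC[C@@H]3[C@H]2CO[C@H]3c4cc(OC)c(O)c(OC)c4
A3 | alternative 1 | bis(Z ketene silyl thioacetal) of the bis-O-(ethylthiocarbonylmethyl) ether of A2 | COc1cc(cc(OC)c1O/C=C(/O[Si](C)(C)C)SCC)[C@@H]2OC[C@@H]3[C@H]2CO[C@H]3c4cc(OC)c(O/C=C(/O[Si](C)(C)C)SCC)c(OC)c4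
A4 | alternative 1 | 4-(benzyloxy)-3-methoxybenzaldehyde (O-benzylvanillin) | COc1cc(C=O)ccc1OCc1ccccc1
A5 | alternative 2 | trans,trans-trisubstituted lactone acetal, C7' carbinol epimers | O=C1O[C@H](O[C@H]2C[C@@H](C)CC[C@@H]2C(C)C)[C@@H](C3(SCCCS3)c4cc(OC)c(OCc5ccccc5)c(OC)c4)[C@@H]1C(O)c6cc(OC)c(OCC=C)c(OC)c6
A6 | alternative 2 | 5-(menthyloxy)furan-2(5H)-one | O=C1O[C@H](O[C@H]2C[C@@H](C)CC[C@@H]2C(C)C)C=C1
A7 | alternative 2 | 2-[4-(benzyloxy)-3,5-dimethoxyphenyl]-2-lithio-1,3-dithiane | [Li]C1(SCCCS1)c1cc(OC)c(OCc2ccccc2)c(OC)c1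
A8 | alternative 2 | 4-(allyloxy)-3,5-dimethoxybenzaldehyde | COc1cc(C=O)cc(OC)c1OCC=C
A9 | alternative 3 | C2-symmetric protected core with both inner units as acetonides | COc1cc(ccc1OCc2ccccc2)[C@@H]3OC(C)(C)OC[C@H]3Oc4c(OC)cc(cc4OC)[C@@H]5OC[C@@H]6[C@H]5CO[C@H]6c7cc(OC)c(O[C@@H]8COC(C)(C)O[C@H]8c9ccc(OCc1ccccc1)c(OC)c9)c(OC)c7
A10 | alternative 3 | (3aS,6aS)-tetrahydro-1H,3H-furo[3,4-c]furan-1,4-diyl diacetate, the bis(lactol acetate) | CC(=O)OC1OC[C@@H]2[C@H]1COC2OC(C)=O
A11 | alternative 3 | arylzinc bromide of the 4-bromo-2,6-dimethoxyphenyl ether of the acetonide-protected erythro unit | COc1cc([Zn]Br)cc(OC)c1O[C@@H]2COC(C)(C)O[C@H]2c3ccc(OCc4ccccc4)c(OC)c3
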